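**Plan**
Numbering: flavan-4-ol half O1–C8a; dearomatised half O1''–C8a''. The central dihydrofuran is O5–C5–C6–C8''–C8a''.
Retrosynthetic cuts, in order: the O4 silyl group; C5''–C4a'' (acyl–vinyl bond of the cyclohexadienone); the C7''(OMe)=C6''–C5'' methoxyacrylate, back to an ethynyl group on C8''; finally C8''–C8a''.
The last cut is a retro [1,2]-Wittig shift. The C8'' oxygen goes back between C8'' and C8a'', so the dihydrofuran becomes a six-membered 4H-1,3-benzodioxin spiro-orthoester, which divides into a salicyl-type diol and a 3-bromo-δ-lactone of similar size.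
Enabling feature: C8a'' is a ketal carbon carrying two ring oxygens (O5, O1'') and the C4a''=C4'' vinyl group, so its radical is well stabilised. Its neighbour C8'' is benzylic, carries an exocyclic oxygen and can carry an alkyne, so its C–H is acidic.
Forward ring order: chroman (unit I) and dihydropyranone (unit II) separately, then benzodioxin (union through two C–O bonds), contraction to the dihydrofuran, cyclohexadienone last.
Stereochemistry: C2 by catalytic asymmetric 1,4-addition; C4 relayed from C2 (cis reduction, Mitsunobu inversion); C2'' bought; C8a'' relayed from C2'' (anomeric equilibrium, then retention); C8'' relayed from C8a''.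

Key step: step 14

Assumption: the (S)-ligand in step 2 is taken to deliver the 2S series; if the sense of induction is the opposite, its antipode is used.

Step 1
Reactants: 1 1-(2-hydroxy-3,4,6-trimethoxyphenyl)ethanone
Product: 3 5,7,8-trimethoxy-4H-chromen-4-one, via enaminone 2 (not isolated)
Conditions: Me2NCH(OMe)2, toluene, 100 °C; then conc. HCl, CH2Cl2, 40 °C
Reagents that add atoms: N,N-dimethylformamide dimethyl acetal, COC(OC)N(C)C
Why: Enaminone chromone synthesis, in which condensation at the acetyl CH3 is followed by acid-induced addition–elimination of the phenol oxygen with loss of dimethylamine; no stereocentre is formed.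

Step 2
Reactants: 3 5,7,8-trimethoxy-4H-chromen-4-one
Product: 4 (2S)-5,7,8-trimethoxy-2-phenylchroman-4-one
Conditions: PhB(OH)2, [Rh(OH)(cod)]2 (cat.), (S)-MeO-F12-BIPHEP (cat.), toluene–H2O, 40 °C
Reagents that add atoms: phenylboronic acid, OB(O)c1ccccc1
Why: Rhodium-catalysed asymmetric 1,4-addition of an arylboronic acid to a chromone, where the electron-poor chiral bisphosphine selects the enone face and sets C2 under conditions mild enough to avoid ring opening.

Step 3
Reactants: 4 (2S)-5,7,8-trimethoxy-2-phenylchroman-4-one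
Product: 5 (2S)-5-hydroxy-7,8-dimethoxy-2-phenylchroman-4-one
Conditions: BCl3, CH2Cl2, −78 → 0 °C; aq. NaHCO3
Reagents that add atoms: none
Why: Chelation-directed ether cleavage removes only the methyl group peri to the carbonyl, because boron bridges O4 and O5, and the low temperature spares C2.

Step 4
Reactants: 5 (2S)-5-hydroxy-7,8-dimethoxy-2-phenylchroman-4-one
Product: 6 (2S,4S)-7,8-dimethoxy-2-phenylchromane-4,5-diol (2,4-cis)
Conditions: NaBH4, MeOH–THF, 0 °C
Reagents that add atoms: none
Why: Borohydride reduction with axial hydride delivery to the half-chair that carries the 2-phenyl group equatorially should give the equatorial, 2,4-cis alcohol (substrate control from C2).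

Step 5
Reactants: 6 (2S,4S)-7,8-dimethoxy-2-phenylchromane-4,5-diol
Product: 7 (2S,4R)-5-hydroxy-7,8-dimethoxy-2-phenylchroman-4-yl 4-nitrobenzoate (2,4-trans)
Conditions: 4-O2NC6H4CO2H, PPh3, DIAD, THF, 0 °C
Reagents that add atoms: 4-nitrobenzoic acid, O=C(O)c1ccc(cc1)[N+](=O)[O-]
Why: Mitsunobu esterification inverts C4 by SN2 displacement of the oxyphosphonium ion, and a competing o-quinone-methide pathway would also add the carboxylate axially, so both converge on the 2,4-trans ester.

Step 6
Reactants: 7 (2S,4R)-5-hydroxy-7,8-dimethoxy-2-phenylchroman-4-yl 4-nitrobenzoate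
Product: 8 (2S,4R)-7,8-dimethoxy-2-phenylchromane-4,5-diol (2,4-trans)
Conditions: LiOH, THF–H2O, 0 °C; 1 M HCl to pH 6
Reagents that add atoms: none
Why: Saponification of the activated benzoate by acyl–oxygen cleavage leaves C4 untouched, and with water as the only nucleophile a stray o-quinone-methide pathway is harmless.

Step 7
Reactants: 8 (2S,4R)-7,8-dimethoxy-2-phenylchromane-4,5-diol
Product: 10 (2S,4R)-4-(tert-butyldimethylsilyloxy)-7,8-dimethoxy-2-phenylchroman-5-ol, via bis-silyl ether 9 (not isolated)
Conditions: TBSOTf, 2,6-lutidine, CH2Cl2, 0 °C; then K2CO3 (cat.), MeOH, rt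
Reagents that add atoms: tert-butyldimethylsilyl triflate, CC(C)(C)[Si](C)(C)OS(=O)(=O)C(F)(F)F
Why: Exhaustive silylation followed by selective methanolysis of the aryl silyl ether works because phenoxide is the far better leaving group on silicon, so the alkyl silyl ether remains.

Step 8
Reactants: 10 (2S,4R)-4-(tert-butyldimethylsilyloxy)-7,8-dimethoxy-2-phenylchroman-5-ol
Product: 11 (2S,4R)-4-(tert-butyldimethylsilyloxy)-5-hydroxy-7,8-dimethoxy-2-phenylchromane-6-carbaldehyde
Conditions: MgCl2, Et3N, (CH2O)n, MeCN, reflux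
Reagents that add atoms: paraformaldehyde (as formaldehyde), C=O
Why: Magnesium-phenolate-directed ortho-formylation (Casnati–Skattebøl) can only attack C6, the single free ring position ortho to the phenol.

Step 9
Reactants: 11 (2S,4R)-4-(tert-butyldimethylsilyloxy)-5-hydroxy-7,8-dimethoxy-2-phenylchromane-6-carbaldehyde
Product: 12 (2S,4R)-4-(tert-butyldimethylsilyloxy)-6-[1-hydroxy-3-(trimethylsilyl)prop-2-ynyl]-7,8-dimethoxy-2-phenylchroman-5-ol (both C8'' epimers)
Conditions: TMSC≡CH, n-BuLi, THF, −78 °C; then 11, −78 → 0 °C; H2O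
Reagents that add atoms: ethynyltrimethylsilane, C#C[Si](C)(C)C
Why: 1,2-Addition of a lithium acetylide to the salicylaldehyde (one extra equivalent is consumed by the phenol) gives both C8'' epimers, which does not matter because this centre is planarised in step 14.

Step 10
Reactants: 13 (S)-1-phenylbut-3-en-1-ol
Product: 14 (S)-1-phenylbut-3-enyl acrylate
Conditions: CH2=CHCOCl, Et3N, DMAP (cat.), CH2Cl2, 0 °C
Reagents that add atoms: acryloyl chloride, C=CC(=O)Cl
Why: O-Acylation of the purchased homoallylic alcohol does not touch its stereocentre (the future C2'').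

Step 11
Reactants: 14 (S)-1-phenylbut-3-enyl acrylate
Product: 15 (S)-6-phenyl-5,6-dihydro-2H-pyran-2-one
Conditions: Grubbs II (cat.), CH2Cl2, reflux
Reagents that add atoms: none
Why: Ring-closing metathesis of an acrylate with a terminal alkene is a standard entry to α,β-unsaturated δ-lactones and is driven by loss of ethylene.

Step 12
Reactants: 15 (S)-6-phenyl-5,6-dihydro-2H-pyran-2-one
Product: 17 (S)-3-bromo-6-phenyl-5,6-dihydro-2H-pyran-2-one, via 3,4-dibromolactone 16 (not isolated)
Conditions: Br2, CH2Cl2, 0 °C; then Et3N, rt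
Reagents that add atoms: bromine, BrBr
Why: Bromine addition followed by E2 loss of HBr through the acidic α-proton is the established route to 3-bromo-5,6-dihydropyran-2-ones and places the handle on the future C4a''.

Step 13
Reactants: 12 propargylic salicyl-type diol; 17 (S)-3-bromo-6-phenyl-5,6-dihydro-2H-pyran-2-one
Product: 18 benzodioxin spiro-orthoester (C8a'' configured as in 26 with O in place of C8''; both C8'' epimers)
Conditions: TMSOMe, TMSOTf (cat.), 4 Å MS, CH2Cl2, −78 → −30 °C; Et3N quench
Reagents that add atoms: none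
Why: Silyl-triflate-catalysed orthoesterification of a lactone with a diol is driven by hexamethyldisiloxane formation and is reversible, so C8a'' should settle with the aryl oxygen O5 axial (the stronger anomeric acceptor, trans to the equatorial 2''-phenyl) and the alkyl oxygen equatorial.

Step 14
Reactants: 18 benzodioxin spiro-orthoester
Product: 21 ring-contracted 8''-methoxy-8''-(trimethylsilylethynyl) dihydrofuran spiroketal (C8'' and C8a'' as in 26), via C8''-lithio orthoester 19 (not isolated), via lithium alkoxide 20 (not isolated)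
Conditions: LDA, THF, −78 → −20 °C; then MeI, DMPU, −20 °C → rt
Reagents that add atoms: iodomethane, CI
Why: Proposed new method: LDA removes the only doubly activated proton of 18 (C8''–H, benzylic, propargylic and α to oxygen); carbanion 19 then undergoes homolysis of the adjacent O–C8a'' bond to a lithium ketyl and a C8a'' radical stabilised by O5, O1'' and the C4a''=C4'' bond, and this pair, held together by the O5–aryl tether, recombines at carbon, so that the six-membered 1,3-benzodioxin contracts to the five-membered dihydrofuran and alkoxide 20 is methylated in the same flask. The closest known reaction type is the acetal [1,2]-Wittig rearrangement of O-glycosides and ketals carrying benzylic or dialkynylmethyl ethers, which joins an anomeric carbon to a carbinol carbon with retention and has built vicinal fully substituted centres; migration of an orthoester carbon and contraction of a benzodioxin are the untested extensions. The only ring closed is the dihydrofuran, by 1,5-recombination of the tethered radical pair (a net 1,2-shift that pushes the oxygen out of the ring), so no exo or endo nucleophilic closure is involved. C8a'' should keep its configuration because the radical can neither leave nor turn over within the tether, and C8'' should be set by the lithium on the ketyl oxygen staying bridged to O1'', which places the new oxygen syn to O1'' and the slim alkynyl group syn to the bulkier C4a''–Br side. The step needs the [1,2]-shift over the [2,3]- and [1,4]-shifts and no halogen–metal exchange: bonding of C8'' to C4'' would put an E-configured C4a''=C8a'' bond into a seven-membered ring, bonding at the silylated alkyne terminus would give a seven-membered cyclic allene, and an amide base leaves the vinyl bromide alone.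

Step 15
Reactants: 21 ring-contracted 8''-methoxy-8''-(trimethylsilylethynyl) spiroketal
Product: 22 8''-ethynyl spiroketal
Conditions: K2CO3 (cat.), MeOH, rt
Reagents that add atoms: none
Why: Base-catalysed protiodesilylation of an alkynylsilane leaves the ketal, the vinyl bromide and the alkyl silyl ether intact.

Step 16
Reactants: 22 8''-ethynyl spiroketal
Product: 23 methyl (E)-β-methoxyacrylate (C8'' cis to the ester)
Conditions: CO (1 atm), Pd(OCOCF3)2 (cat.), bis(oxazoline) ligand (cat.), p-benzoquinone, MeOH, 0 °C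
Reagents that add atoms: carbon monoxide, [C-]#[O+]; methanol, CO
Why: Palladium(II)-catalysed oxidative methoxycarbonylation of a terminal alkyne (anti-methoxypalladation at the internal carbon, CO insertion with retention, methanolysis) fixes the methoxy group on C7'' and places the ester cis to C8'', the geometry the ring closure needs.

Step 17
Reactants: 23 methyl (E)-β-methoxyacrylate
Product: 25 O4-TBS ether of 6''-demethoxyneocalycopterone, via vinyllithium 24 (not isolated)
Conditions: t-BuLi (2 equiv), THF–Et2O–pentane, −100 → −78 °C; H2O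
Reagents that add atoms: none
Why: Parham-type cyclisation, in which bromine–lithium exchange outruns attack on the deactivated vinylogous carbonate and the C4a'' vinyllithium then acylates intramolecularly (6-exo-trig at the ester carbonyl), which is possible only when the acrylate is syn to C4a''.

Step 18
Reactants: 25 O4-TBS ether of 6''-demethoxyneocalycopterone
Product: 26 6''-demethoxyneocalycopterone
Conditions: TBAF, AcOH, THF, 0 °C → rt
Reagents that add atoms: none
Why: Buffered fluoride desilylation frees the C4 alcohol without the basicity that could deprotonate C3'' or the acidity that could ionise the C8a'' ketal.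

**Compound list**
1 | 1-(2-hydroxy-3,4,6-trimethoxyphenyl)ethanone | CC(=O)c1c(O)c(OC)c(OC)cc1OC | starting material
2 | (E)-3-(dimethylamino)-1-(2-hydroxy-3,4,6-trimethoxyphenyl)prop-2-en-1-one | CN(C)/C=C/C(=O)c1c(O)c(OC)c(OC)cc1OC | intermediate
3 | 5,7,8-trimethoxy-4H-chromen-4-one | O=c1ccoc2c(OC)c(OC)cc(OC)c12 | intermediate
4 | (2S)-5,7,8-trimethoxy-2-phenylchroman-4-one | O=C1C[C@@H](c2ccccc2)Oc2c(OC)c(OC)cc(OC)c12 | intermediate
5 | (2S)-5-hydroxy-7,8-dimethoxy-2-phenylchroman-4-one | O=C1C[C@@H](c2ccccc2)Oc2c(OC)c(OC)cc(O)c12 | intermediate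
6 | (2S,4S)-7,8-dimethoxy-2-phenylchromane-4,5-diol (cis) | Oc1c2c(c(OC)c(OC)c1)O[C@H](c1ccccc1)C[C@@H]2O | intermediate
7 | (2S,4R)-5-hydroxy-7,8-dimethoxy-2-phenylchroman-4-yl 4-nitrobenzoate (trans) | Oc1c2c(c(OC)c(OC)c1)O[C@H](c1ccccc1)C[C@H]2OC(=O)c1ccc([N+](=O)[O-])cc1 | intermediate
8 | (2S,4R)-7,8-dimethoxy-2-phenylchromane-4,5-diol (trans) | Oc1c2c(c(OC)c(OC)c1)O[C@H](c1ccccc1)C[C@H]2O | intermediate
9 | (2S,4R)-4,5-bis(tert-butyldimethylsilyloxy)-7,8-dimethoxy-2-phenylchromane | CC(C)(C)[Si](C)(C)Oc1c2c(c(OC)c(OC)c1)O[C@H](c1ccccc1)C[C@H]2O[Si](C)(C)C(C)(C)C | intermediate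
10 | (2S,4R)-4-(tert-butyldimethylsilyloxy)-7,8-dimethoxy-2-phenylchroman-5-ol | Oc1c2c(c(OC)c(OC)c1)O[C@H](c1ccccc1)C[C@H]2O[Si](C)(C)C(C)(C)C | intermediate
11 | (2S,4R)-4-(tert-butyldimethylsilyloxy)-5-hydroxy-7,8-dimethoxy-2-phenylchromane-6-carbaldehyde | Oc1c2c(c(OC)c(OC)c1C=O)O[C@H](c1ccccc1)C[C@H]2O[Si](C)(C)C(C)(C)C | intermediate
12 | (2S,4R)-4-(tert-butyldimethylsilyloxy)-6-[1-hydroxy-3-(trimethylsilyl)prop-2-ynyl]-7,8-dimethoxy-2-phenylchroman-5-ol, both carbinol epimers | Oc1c2c(c(OC)c(OC)c1C(O)C#C[Si](C)(C)C)O[C@H](c1ccccc1)C[C@H]2O[Si](C)(C)C(C)(C)C | intermediate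
13 | (S)-1-phenylbut-3-en-1-ol | C=CC[C@H](O)c1ccccc1 | starting material
14 | (S)-1-phenylbut-3-enyl acrylate | C=CC[C@H](OC(=O)C=C)c1ccccc1 | intermediate
15 | (S)-6-phenyl-5,6-dihydro-2H-pyran-2-one | O=C1C=CC[C@@H](c2ccccc2)O1 | intermediate
16 | (6S)-3,4-dibromo-6-phenyltetrahydropyran-2-one | O=C1C(Br)C(Br)C[C@@H](c2ccccc2)O1 | intermediate
17 | (S)-3-bromo-6-phenyl-5,6-dihydro-2H-pyran-2-one | O=C1C(Br)=CC[C@@H](c2ccccc2)O1 | intermediate
18 | benzodioxin spiro-orthoester: C8a'' bears O5 (axial, trans to 2''-Ph), O8'' (equatorial, cis to 2''-Ph), O1'' and C4a''(Br)=C4''; C8'' bears H and C≡C–TMS (both epimers) | BrC1=CC[C@@H](c2ccccc2)O[C@]13Oc2c4c(c(OC)c(OC)c2C(C#C[Si](C)(C)C)O3)O[C@H](c2ccccc2)C[C@H]4O[Si](C)(C)C(C)(C)C | intermediate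
19 | C8''-lithio derivative of 18 | BrC1=CC[C@@H](c2ccccc2)O[C@]13Oc2c4c(c(OC)c(OC)c2C([Li])(C#C[Si](C)(C)C)O3)O[C@H](c2ccccc2)C[C@H]4O[Si](C)(C)C(C)(C)C | intermediate
20 | lithium C8''-alkoxide of the ring-contracted dihydrofuran spiroketal | BrC1=CC[C@@H](c2ccccc2)O[C@]13Oc2c4c(c(OC)c(OC)c2[C@]3([O-])C#C[Si](C)(C)C)O[C@H](c2ccccc2)C[C@H]4O[Si](C)(C)C(C)(C)C.[Li+] | intermediate
21 | 8''-methoxy-8''-(trimethylsilylethynyl) dihydrofuran spiroketal, C8''/C8a'' as in 26 | BrC1=CC[C@@H](c2ccccc2)O[C@]13Oc2c4c(c(OC)c(OC)c2[C@]3(OC)C#C[Si](C)(C)C)O[C@H](c2ccccc2)C[C@H]4O[Si](C)(C)C(C)(C)C | intermediate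
22 | 8''-ethynyl-8''-methoxy dihydrofuran spiroketal | BrC1=CC[C@@H](c2ccccc2)O[C@]13Oc2c4c(c(OC)c(OC)c2[C@]3(OC)C#C)O[C@H](c2ccccc2)C[C@H]4O[Si](C)(C)C(C)(C)C | intermediate
23 | methyl (E)-3-methoxyacrylate attached at C3 to C8'' (C8'' cis to the ester) | BrC1=CC[C@@H](c2ccccc2)O[C@]13Oc2c4c(c(OC)c(OC)c2[C@]3(OC)/C(OC)=C\C(=O)OC)O[C@H](c2ccccc2)C[C@H]4O[Si](C)(C)C(C)(C)C | intermediate
24 | C4a''-vinyllithium derived from 23 | [Li]C1=CC[C@@H](c2ccccc2)O[C@]13Oc2c4c(c(OC)c(OC)c2[C@]3(OC)/C(OC)=C\C(=O)OC)O[C@H](c2ccccc2)C[C@H]4O[Si](C)(C)C(C)(C)C | intermediate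
25 | O4-(tert-butyldimethylsilyl)-6''-demethoxyneocalycopterone | COC1=CC(=O)C2=CC[C@@H](c3ccccc3)O[C@]23Oc2c4c(c(OC)c(OC)c2[C@]13OC)O[C@H](c1ccccc1)C[C@H]4O[Si](C)(C)C(C)(C)C | intermediate
26 | 6''-demethoxyneocalycopterone | COC1=CC(=O)C2=CC[C@@H](c3ccccc3)O[C@]23Oc2c4c(c(OC)c(OC)c2[C@]13OC)O[C@H](c1ccccc1)C[C@H]4O | target

Total steps: 18. Longest linear sequence: 15 (steps 1–9 and 13–18).

**Steps most likely to fail**

Step 14. The stabilised carbanion may fragment by retro-cleavage into the lactone before the O–C8a'' bond homolyses. The radical pair may also recombine with poor facial selectivity at C8'', or C8a'' may lose its configuration. The fallback uses known polar chemistry, sets out from 11 and returns at 21. The phenol is masked (MOMCl, i-Pr2NEt) to give the MOM-protected aldehyde F1. Addition of LiC≡CTMS and quenching of the alkoxide with MeI gives the propargylic methyl ether F2. Deprotonation at C8'' (n-BuLi, THF, −78 °C) and 1,2-addition of the carbanion to the carbonyl group of 17 gives the lactol F3. TsOH (cat.) in CH2Cl2–MeOH then removes the MOM group and closes the spiroketal under thermodynamic anomeric control, giving 21 after separation from its C8'' epimer.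

Step 13. The Lewis acid may ionise the doubly activated C8''–O bond of the electron-rich diol, and the equilibrium may disfavour addition to a conjugated lactone carbonyl. The fallback sets out from 17 and returns at 18. The lactone is O-methylated (Me3OBF4, CH2Cl2) and quenched with NaOMe to give the isolated 2,2-dimethoxy ortholactone F4. This exchanges both methoxy groups for the two hydroxyl groups of 12 under PPTS catalysis, with removal of methanol.

Step 17. Proton transfer to the vinyllithium, α-lithiation of the acrylate, or attack of excess alkyllithium on the newly formed dienone may outrun the acylation. The fallback sets out from 23 and returns at 25. DIBAL-H reduction gives the allylic alcohol F5, and MnO2 oxidation gives the β-methoxy enal F6. Nozaki–Hiyama–Kishi cyclisation (CrCl2, NiCl2 cat., DMF) joins C4a'' to C5'' and gives the cyclic dienol F7. Dess–Martin oxidation then gives 25.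

**Further compounds**
F1 | step 14 | (2S,4R)-4-(tert-butyldimethylsilyloxy)-7,8-dimethoxy-5-(methoxymethoxy)-2-phenylchromane-6-carbaldehyde | COCOc1c2c(c(OC)c(OC)c1C=O)O[C@H](c1ccccc1)C[C@H]2O[Si](C)(C)C(C)(C)C
F2 | step 14 | (2S,4R)-4-(tert-butyldimethylsilyloxy)-7,8-dimethoxy-6-[1-methoxy-3-(trimethylsilyl)prop-2-ynyl]-5-(methoxymethoxy)-2-phenylchromane | COCOc1c2c(c(OC)c(OC)c1C(OC)C#C[Si](C)(C)C)O[C@H](c1ccccc1)C[C@H]2O[Si](C)(C)C(C)(C)C
F3 | step 14 | lactol from addition of lithiated F2 to 17 (C8'' and C8a'' unassigned) | BrC1=CC[C@@H](c2ccccc2)OC1(O)C(OC)(C#C[Si](C)(C)C)c1c(OCOC)c2c(c(OC)c1OC)O[C@H](c1ccccc1)C[C@H]2O[Si](C)(C)C(C)(C)C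
F4 | step 13 | (S)-3-bromo-2,2-dimethoxy-6-phenyl-5,6-dihydro-2H-pyran | COC1(OC)C(Br)=CC[C@@H](c2ccccc2)O1
F5 | step 17 | allylic alcohol from reduction of 23 | BrC1=CC[C@@H](c2ccccc2)O[C@]13Oc2c4c(c(OC)c(OC)c2[C@]3(OC)/C(OC)=C\CO)O[C@H](c2ccccc2)C[C@H]4O[Si](C)(C)C(C)(C)C
F6 | step 17 | β-methoxy enal from oxidation of F5 | BrC1=CC[C@@H](c2ccccc2)O[C@]13Oc2c4c(c(OC)c(OC)c2[C@]3(OC)/C(OC)=C\C=O)O[C@H](c2ccccc2)C[C@H]4O[Si](C)(C)C(C)(C)C
F7 | step 17 | C5''-carbinol of 25 (C5'' unassigned) | COC1=CC(O)C2=CC[C@@H](c3ccccc3)O[C@]23Oc2c4c(c(OC)c(OC)c2[C@]13OC)O[C@H](c1ccccc1)C[C@H]4O[Si](C)(C)C(C)(C)C
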